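Ring C, a benzene carrying oxygen on five adjacent carbons (C4, C5, C6, C1, C2) and hydrogen only on C3, is disconnected at the C3–C4 bond into a squarate-derived cyclobutenone plus a 1-ethoxyvinyl unit. Heating the 4-silyloxy-4-(1-ethoxyvinyl)cyclobutenone opens the four-membered ring and recloses it as the six-membered ring C, giving in one operation a pentaoxygenated phenol in which ring D is already on O5, C4 carries the free hydroxyl and O1 is marked by silicon for later arylation. The precursor has the squarate oxygens as methoxy (C6) and 3,4,5-trimethoxyphenoxy (C5, ring D), a silyl ether on the quaternary carbon (C1) and the enol ether that supplies C2 and C3.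

Key step: step 4

Numbering used: ring A is the terminal 2,4,6-trioxygenated ring and ring B the 3,4-dioxygenated ring that carries rings A and C. Ring C is the central ring (C1 bears O–ring B, C2 OH, C3 H, C4 OH, C5 O–ring D, C6 OH). Ring D is the terminal 3,4,5-trioxygenated ring.

Remark on the chemistry: the cyclobutenone compounds 8 and 9 (and F1, F9, F10) are racemic. Their only stereocentre is destroyed in step 4 and the target is achiral, so no stereocontrol is required.

Design choices: methanol is introduced on the dichloride before the phenol, so that no free methanol ever meets the labile aryl squarate. The tertiary alkoxide is silylated in the same flask, so that the acid- and heat-sensitive free carbinol is never handled.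

Step 1
Reactants: 1 squaric acid (3,4-dihydroxycyclobut-3-ene-1,2-dione)
Product: 2 squaric acid dichloride (3,4-dichlorocyclobut-3-ene-1,2-dione)
Conditions: (COCl)2 (2.2 equiv), DMF (cat.), 1,2-dichloroethane, 50 °C
Reagents that add atoms: oxalyl chloride, ClC(=O)C(Cl)=O
Why: Vilsmeier-type deoxychlorination converts the vinylogous diacid into its vinylogous bis-acid chloride, the standard activated form of squaric acid.

Step 2
Reactants: 2 squaric acid dichloride; 3 3,4,5-trimethoxyphenol
Product: 5 3-methoxy-4-(3,4,5-trimethoxyphenoxy)cyclobut-3-ene-1,2-dione, via 3-chloro-4-methoxycyclobut-3-ene-1,2-dione 4 (not isolated)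
Conditions: MeOH (1.0 equiv), CH2Cl2, 0 °C → rt, N2 sweep; then 3 (1.0 equiv), Et3N (1.1 equiv), −78 → 0 °C
Reagents that add atoms: methanol, CO
Why: Two successive addition–elimination steps (vinylogous acyl substitution) are separable because the first methoxy donor deactivates the ring towards a second methanolysis, and the phenoxide then displaces chloride, the far better leaving group, and not methoxide.

Step 3
Reactants: 5 3-methoxy-4-(3,4,5-trimethoxyphenoxy)cyclobut-3-ene-1,2-dione; 6 ethyl vinyl ether
Product: 9 4-(tert-butyldimethylsilyloxy)-4-(1-ethoxyvinyl)-3-methoxy-2-(3,4,5-trimethoxyphenoxy)cyclobut-2-en-1-one (racemic), via 1-ethoxyvinyllithium 7 (not isolated), via lithium alkoxide 8 (not isolated)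
Conditions: 6 (excess), t-BuLi (1.2 equiv), THF, −78 → 0 °C; cannulate into 5, THF, −78 °C; then TBSOTf (1.4 equiv), −78 → −20 °C; NaHCO3 quench
Reagents that add atoms: tert-butyldimethylsilyl trifluoromethanesulfonate, CC(C)(C)[Si](C)(C)OS(=O)(=O)C(F)(F)F
Why: α-Lithiation of the enol ether gives a vinyllithium whose 1,2-addition should go to the more electrophilic carbonyl, the one vinylogous to the weakly donating aryloxy group and next to the small methoxy-bearing carbon, and the tertiary lithium alkoxide is then O-silylated by the silyl triflate, the quaternary centre arising as a racemate because the squarate is planar and achiral.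

Step 4
Reactants: 9 4-(tert-butyldimethylsilyloxy)-4-(1-ethoxyvinyl)-3-methoxy-2-(3,4,5-trimethoxyphenoxy)cyclobut-2-en-1-one
Product: 12 4-(tert-butyldimethylsilyloxy)-5-ethoxy-3-methoxy-2-(3,4,5-trimethoxyphenoxy)phenol, via dienylketene 10 (not isolated), via cyclohexadienone 11 (not isolated)
Conditions: PhMe (degassed, dilute), 110 °C, base-washed glassware
Reagents that add atoms: none
Why: Heating breaks the C1–C4 bond of the cyclobutenone in a conrotatory 4-electron electrocyclic opening in which the silyloxy donor turns outward and the 1-ethoxyvinyl group inward, so that dienylketene 10 forms with the (Z) geometry that places the ketene carbon next to the vinyl CH2. A thermal disrotatory 6-electron electrocyclisation then joins these two carbons (C4–C3 of ring C) and closes the six-membered ring as cyclohexadienone 11, whose enolisation to the aromatic phenol 12 makes the cascade irreversible. The closest known reaction type is the Moore rearrangement of squarate-derived 4-alkenyl-4-hydroxy- or 4-silyloxycyclobutenones to hydroquinones and their monoethers. No stereocentre is created, and the racemic quaternary carbon of 9 becomes the planar silyloxy-bearing C1. The step needs outward rotation of the silyloxy group, which the strong preference of oxygen donors for the outward position secures, and it needs no regiocontrol of its own because the order of the four oxygen substituents was fixed in 9. Dilute, degassed and acid-free conditions should keep the enol ether and the electron-rich phenol intact.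

Step 5
Reactants: 12 4-(tert-butyldimethylsilyloxy)-5-ethoxy-3-methoxy-2-(3,4,5-trimethoxyphenoxy)phenol
Product: 13 tert-butyl[6-ethoxy-2,4-dimethoxy-3-(3,4,5-trimethoxyphenoxy)phenoxy]dimethylsilane
Conditions: MeI, K2CO3 (anhydrous), acetone, 40 °C
Reagents that add atoms: iodomethane, CI
Why: Williamson O-methylation caps the only free phenol (C4–OH), while the aryl silyl ether, shielded by two ortho alkoxy groups, should tolerate anhydrous carbonate in acetone.

Step 6
Reactants: 13 tert-butyl[6-ethoxy-2,4-dimethoxy-3-(3,4,5-trimethoxyphenoxy)phenoxy]dimethylsilane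
Product: 14 6-ethoxy-2,4-dimethoxy-3-(3,4,5-trimethoxyphenoxy)phenol
Conditions: Bu4NF, AcOH, THF, 0 °C
Reagents that add atoms: none
Why: Fluoride-mediated desilylation, driven by Si–F bond formation, frees the C1 hydroxyl, and the acetic acid buffer keeps the electron-rich phenol protonated and away from air oxidation.

Step 7
Reactants: 15 1-bromo-2,3-dimethoxybenzene
Product: 17 (3-bromo-4,5-dimethoxyphenyl)boronic acid, via pinacol boronate 16 (not isolated)
Conditions: B2pin2 (0.6 equiv), [Ir(OMe)(cod)]2 (cat.), 4,4'-di-tert-butyl-2,2'-bipyridine (cat.), THF, 80 °C; then NaIO4, aq. HCl, THF/H2O, rt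
Reagents that add atoms: bis(pinacolato)diboron, CC1(C)OB(OC1(C)C)B1OC(C)(C)C(C)(C)O1; water, O
Why: Sterically controlled iridium-catalysed C–H borylation of a 1,2,3-trisubstituted arene should take place at C5, the only C–H without an ortho substituent, leaving the C–Br bond untouched, and periodate cleavage of the released pinacol drives hydrolysis to the boronic acid.

Step 8
Reactants: 17 (3-bromo-4,5-dimethoxyphenyl)boronic acid; 18 2,4,6-trimethoxyphenol
Product: 19 1-bromo-2,3-dimethoxy-5-(2,4,6-trimethoxyphenoxy)benzene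
Conditions: Cu(OAc)2 (20 mol%), pyridine, 4 Å MS, CH2Cl2, O2 (1 atm), rt; 17 in excess
Reagents that add atoms: none
Why: Chan–Lam oxidative C–O coupling proceeds by transmetalation of the unhindered arylboronic acid to divalent copper and reductive elimination from a trivalent copper aryl phenoxide at room temperature, conditions that leave the aryl bromide inert and accept di-ortho-substituted phenols.

Step 9
Reactants: 14 6-ethoxy-2,4-dimethoxy-3-(3,4,5-trimethoxyphenoxy)phenol; 19 1-bromo-2,3-dimethoxy-5-(2,4,6-trimethoxyphenoxy)benzene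
Product: 20 2-[2,3-dimethoxy-5-(2,4,6-trimethoxyphenoxy)phenoxy]-1-ethoxy-3,5-dimethoxy-4-(3,4,5-trimethoxyphenoxy)benzene
Conditions: CuI (20 mol%), picolinic acid (40 mol%), K3PO4, DMSO, 110 °C, Ar
Reagents that add atoms: none
Why: Ligand-accelerated Ullmann diaryl ether synthesis, in which a picolinate-bound monovalent copper phenoxide adds oxidatively to the aryl bromide and releases the ether by reductive elimination, uses a catalyst system suited to ortho-substituted halides and 2,6-disubstituted phenols.

Step 10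
Reactants: 20 2-[2,3-dimethoxy-5-(2,4,6-trimethoxyphenoxy)phenoxy]-1-ethoxy-3,5-dimethoxy-4-(3,4,5-trimethoxyphenoxy)benzene
Product: 21 2-[2,3-dihydroxy-5-(2,4,6-trihydroxyphenoxy)phenoxy]-4-(3,4,5-trihydroxyphenoxy)benzene-1,3,5-triol (CNP0214481.0)
Conditions: BBr3 (excess), CH2Cl2, −78 °C → rt; degassed H2O, 0 °C; work-up under Ar
Reagents that add atoms: none
Why: Lewis acid mediated ether cleavage, in which each alkoxy oxygen binds boron and bromide attacks the methyl or ethyl carbon by SN2, should remove all eleven alkyl groups while the three diaryl ether bonds, which offer no sp3 carbon, stay intact.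

Compound list
1 | squaric acid (3,4-dihydroxycyclobut-3-ene-1,2-dione) | OC1=C(O)C(=O)C1=O | starting material
2 | squaric acid dichloride (3,4-dichlorocyclobut-3-ene-1,2-dione) | ClC1=C(Cl)C(=O)C1=O | intermediate
3 | 3,4,5-trimethoxyphenol | COc1cc(O)cc(OC)c1OC | starting material
4 | 3-chloro-4-methoxycyclobut-3-ene-1,2-dione (not isolated) | COC1=C(Cl)C(=O)C1=O | intermediate
5 | 3-methoxy-4-(3,4,5-trimethoxyphenoxy)cyclobut-3-ene-1,2-dione | COC1=C(Oc2cc(OC)c(OC)c(OC)c2)C(=O)C1=O | intermediate
6 | ethyl vinyl ether | C=COCC | starting material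
7 | 1-ethoxyvinyllithium (not isolated) | [Li]C(=C)OCC | intermediate
8 | lithium 1-(1-ethoxyvinyl)-2-methoxy-4-oxo-3-(3,4,5-trimethoxyphenoxy)cyclobut-2-en-1-olate (racemic, one enantiomer drawn; not isolated) | CCOC(=C)[C@@]1([O-])C(OC)=C(Oc2cc(OC)c(OC)c(OC)c2)C1=O.[Li+] | intermediate
9 | 4-(tert-butyldimethylsilyloxy)-4-(1-ethoxyvinyl)-3-methoxy-2-(3,4,5-trimethoxyphenoxy)cyclobut-2-en-1-one (racemic, one enantiomer drawn) | CCOC(=C)[C@@]1(O[Si](C)(C)C(C)(C)C)C(OC)=C(Oc2cc(OC)c(OC)c(OC)c2)C1=O | intermediate
10 | (3Z)-4-(tert-butyldimethylsilyloxy)-5-ethoxy-3-methoxy-2-(3,4,5-trimethoxyphenoxy)hexa-1,3,5-trien-1-one (dienylketene; not isolated) | O=C=C(Oc1cc(OC)c(OC)c(OC)c1)/C(OC)=C(/O[Si](C)(C)C(C)(C)C)C(=C)OCC | intermediate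
11 | 4-(tert-butyldimethylsilyloxy)-5-ethoxy-3-methoxy-2-(3,4,5-trimethoxyphenoxy)cyclohexa-2,4-dien-1-one (not isolated) | O=C1CC(OCC)=C(O[Si](C)(C)C(C)(C)C)C(OC)=C1Oc1cc(OC)c(OC)c(OC)c1 | intermediate
12 | 4-(tert-butyldimethylsilyloxy)-5-ethoxy-3-methoxy-2-(3,4,5-trimethoxyphenoxy)phenol | Oc1cc(OCC)c(O[Si](C)(C)C(C)(C)C)c(OC)c1Oc1cc(OC)c(OC)c(OC)c1 | intermediate
13 | tert-butyl[6-ethoxy-2,4-dimethoxy-3-(3,4,5-trimethoxyphenoxy)phenoxy]dimethylsilane | COc1cc(OCC)c(O[Si](C)(C)C(C)(C)C)c(OC)c1Oc1cc(OC)c(OC)c(OC)c1 | intermediate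
14 | 6-ethoxy-2,4-dimethoxy-3-(3,4,5-trimethoxyphenoxy)phenol | COc1cc(OCC)c(O)c(OC)c1Oc1cc(OC)c(OC)c(OC)c1 | intermediate
15 | 1-bromo-2,3-dimethoxybenzene | COc1cccc(Br)c1OC | starting material
16 | 2-(3-bromo-4,5-dimethoxyphenyl)-4,4,5,5-tetramethyl-1,3,2-dioxaborolane (not isolated) | COc1cc(B2OC(C)(C)C(C)(C)O2)cc(Br)c1OC | intermediate
17 | (3-bromo-4,5-dimethoxyphenyl)boronic acid | COc1cc(B(O)O)cc(Br)c1OC | intermediate
18 | 2,4,6-trimethoxyphenol | COc1cc(OC)c(O)c(OC)c1 | starting material
19 | 1-bromo-2,3-dimethoxy-5-(2,4,6-trimethoxyphenoxy)benzene | COc1cc(OC)c(Oc2cc(OC)c(OC)c(Br)c2)c(OC)c1 | intermediate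
20 | 2-[2,3-dimethoxy-5-(2,4,6-trimethoxyphenoxy)phenoxy]-1-ethoxy-3,5-dimethoxy-4-(3,4,5-trimethoxyphenoxy)benzene (ten methyl ethers, one ethyl ether) | COc1cc(OC)c(Oc2cc(OC)c(OC)c(Oc3c(OCC)cc(OC)c(Oc4cc(OC)c(OC)c(OC)c4)c3OC)c2)c(OC)c1 | intermediate
21 | 2-[2,3-dihydroxy-5-(2,4,6-trihydroxyphenoxy)phenoxy]-4-(3,4,5-trihydroxyphenoxy)benzene-1,3,5-triol | Oc1cc(O)c(Oc2cc(O)c(O)c(Oc3c(O)cc(O)c(Oc4cc(O)c(O)c(O)c4)c3O)c2)c(O)c1 | target

Total step count: 10
Longest linear sequence: 8 steps (steps 1–6, 9, 10); the ring A–ring B bromide is made in a 2-step branch (steps 7, 8).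

Steps most likely to fail

Step 4. The silyl group may be lost or transferred before ring opening, or traces of acid may trigger rearrangement of the silyloxy enol ether, so that the cascade is diverted before the 6-electron closure. The fallback runs the rearrangement in its classical free-hydroxyl form and differentiates the two oxygens afterwards. It sets out from 5: the adduct 8 is formed as in step 3 but quenched with aqueous NH4Cl to give 4-(1-ethoxyvinyl)-4-hydroxy-3-methoxy-2-(3,4,5-trimethoxyphenoxy)cyclobut-2-en-1-one F1. Heating F1 in degassed toluene should pass through the hydroxy dienylketene F2 and the hydroxy cyclohexadienone F3 to 5-ethoxy-3-methoxy-2-(3,4,5-trimethoxyphenoxy)benzene-1,4-diol F4. Oxidation with Ag2O in the work-up gives 5-ethoxy-3-methoxy-2-(3,4,5-trimethoxyphenoxy)cyclohexa-2,5-diene-1,4-dione F5 as the stable, purifiable form. Reduction of F5 with Na2S2O4 regenerates F4, and one equivalent of MeI with K2CO3 under argon should methylate the hydroxyl flanked by H and aryloxy (C4) in preference to the one between two alkoxy groups. The fallback returns to the route at 14.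

Step 9. Oxidative addition to the electron-rich, ortho-substituted bromide and C–O bond formation with the doubly ortho-substituted phenoxide may both be slow, so that protodebromination and degradation of the phenoxide at 110 °C overtake coupling. The fallback inverts the polarity of ring B and couples oxidatively at room temperature. It sets out from 19: Miyaura borylation (B2pin2, Pd(dppf)Cl2, KOAc, dioxane, 90 °C) gives 2-[2,3-dimethoxy-5-(2,4,6-trimethoxyphenoxy)phenyl]-4,4,5,5-tetramethyl-1,3,2-dioxaborolane F6. Treatment with NaIO4 and aqueous HCl gives [2,3-dimethoxy-5-(2,4,6-trimethoxyphenoxy)phenyl]boronic acid F7. Chan–Lam coupling of F7 with 14 (Cu(OAc)2, pyridine, 4 Å MS, CH2Cl2, air, rt) returns to the route at 20.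

Step 3. The vinyllithium may discriminate poorly between the two ring carbonyls, or may attack the aryloxy-bearing ring carbon and expel aryloxide. The fallback removes the site question by using a symmetric squarate and sets the methoxy group afterwards by the polarity of the enone. It sets out from 2: two equivalents of 3 with Et3N in CH2Cl2 give 3,4-bis(3,4,5-trimethoxyphenoxy)cyclobut-3-ene-1,2-dione F8. Addition of 7 at −78 °C gives the lithium alkoxide F9, and TBSOTf converts it into 4-(tert-butyldimethylsilyloxy)-4-(1-ethoxyvinyl)-2,3-bis(3,4,5-trimethoxyphenoxy)cyclobut-2-en-1-one F10. NaOMe (1 equiv) in MeOH/THF at −20 °C should exchange only the aryloxy group on the β-carbon of the enone by addition–elimination, because the α-aryloxy group cannot be displaced in this way. The fallback returns to the route at 9.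

Further compounds
F1 | step 4 | 4-(1-ethoxyvinyl)-4-hydroxy-3-methoxy-2-(3,4,5-trimethoxyphenoxy)cyclobut-2-en-1-one (racemic, one enantiomer drawn) | CCOC(=C)[C@@]1(O)C(OC)=C(Oc2cc(OC)c(OC)c(OC)c2)C1=O
F2 | step 4 | (3Z)-5-ethoxy-4-hydroxy-3-methoxy-2-(3,4,5-trimethoxyphenoxy)hexa-1,3,5-trien-1-one | O=C=C(Oc1cc(OC)c(OC)c(OC)c1)/C(OC)=C(/O)C(=C)OCC
F3 | step 4 | 5-ethoxy-4-hydroxy-3-methoxy-2-(3,4,5-trimethoxyphenoxy)cyclohexa-2,4-dien-1-one | O=C1CC(OCC)=C(O)C(OC)=C1Oc1cc(OC)c(OC)c(OC)c1
F4 | step 4 | 5-ethoxy-3-methoxy-2-(3,4,5-trimethoxyphenoxy)benzene-1,4-diol | CCOc1cc(O)c(Oc2cc(OC)c(OC)c(OC)c2)c(OC)c1O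
F5 | step 4 | 5-ethoxy-3-methoxy-2-(3,4,5-trimethoxyphenoxy)cyclohexa-2,5-diene-1,4-dione | CCOC1=CC(=O)C(Oc2cc(OC)c(OC)c(OC)c2)=C(OC)C1=O
F6 | step 9 | 2-[2,3-dimethoxy-5-(2,4,6-trimethoxyphenoxy)phenyl]-4,4,5,5-tetramethyl-1,3,2-dioxaborolane | COc1cc(OC)c(Oc2cc(OC)c(OC)c(B3OC(C)(C)C(C)(C)O3)c2)c(OC)c1
F7 | step 9 | [2,3-dimethoxy-5-(2,4,6-trimethoxyphenoxy)phenyl]boronic acid | COc1cc(OC)c(Oc2cc(OC)c(OC)c(B(O)O)c2)c(OC)c1
F8 | step 3 | 3,4-bis(3,4,5-trimethoxyphenoxy)cyclobut-3-ene-1,2-dione | COc1cc(OC2=C(Oc3cc(OC)c(OC)c(OC)c3)C(=O)C2=O)cc(OC)c1OC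
F9 | step 3 | lithium 1-(1-ethoxyvinyl)-4-oxo-2,3-bis(3,4,5-trimethoxyphenoxy)cyclobut-2-en-1-olate (racemic, one enantiomer drawn) | CCOC(=C)[C@@]1([O-])C(Oc2cc(OC)c(OC)c(OC)c2)=C(Oc2cc(OC)c(OC)c(OC)c2)C1=O.[Li+]
F10 | step 3 | 4-(tert-butyldimethylsilyloxy)-4-(1-ethoxyvinyl)-2,3-bis(3,4,5-trimethoxyphenoxy)cyclobut-2-en-1-one (racemic, one enantiomer drawn) | CCOC(=C)[C@@]1(O[Si](C)(C)C(C)(C)C)C(Oc2cc(OC)c(OC)c(OC)c2)=C(Oc2cc(OC)c(OC)c(OC)c2)C1=O
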